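Count in mol% minutes, free catalyst loading times time, the clock on which you can lay the starting material of the three earlier runs side by side.

common to all: starting material 10 mM; second catalyst 20 mol%
- south: partner 0.90 equiv; free catalyst 4.8 mol%; run made earlier
- west: partner 0.90 equiv; free catalyst 3.2 mol%; run made earlier
- east: partner 0.90 equiv; free catalyst 7.2 mol%; run made earlier
- beta: partner 0.900 equiv; free catalyst 4.8 mol%; plug flow through a tube for 40 min, no back-mixing; time 40 min
- delta: partner 0.900 equiv (fed, over 32.0 min); free catalyst 4.8 mol%; all but partner at the start; partner goes in evenly over 32.0 min, the run ends at 40 min; time 40 min
- epsilon: partner 0.900 equiv; free catalyst 4.8 mol%; a single well-mixed tank run continuously and read at steady state, 40 min in it on average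
- gamma: partner 0.900 equiv; free catalyst 4.8 mol%; a closed flask charged with all of it at once and left for 40 min; time 40 min

- south (time / min: target / %, starting material / %): 1.33: 0.4, 92.3; 4.00: 4.6, 80.6; 6.00: 5.8, 73.1; 10.0: 10.9, 59.4; 15.0: 16.2, 47.1; 20.0: 21.5, 37.6; 25.0: 24.5, 31.5
- west (time / min: target / %, starting material / %): 2.00: 1.4, 93.4; 3.00: 3.6, 90.3; 4.00: 3.4, 86.5; 6.00: 4.5, 79.8; 10.0: 10.8, 70.6; 15.0: 14.8, 58.3; 25.0: 21.3, 41.6
- east (time / min: target / %, starting material / %): 2.00: 1.1, 85.0; 3.00: 3.5, 77.7; 4.00: 4.1, 71.4; 6.00: 8.2, 62.7; 10.0: 16.3, 47.1; 15.0: 22.5, 35.7; 25.0: 28.0, 21.5

(scatter of a reading: 1 percentage point)

- the stated concentrations are those of everything mixed, before any reaction; amounts are the same in each set-up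
- the feed brings no volume worth counting
- the earlier runs were made in a closed, stirred flask

- the set-up with the highest amount of target at the outlet or at the end, in percent of the starting material put in ("none" if the first two lie within 2 percentage points) (beta / delta / epsilon / gamma / none)
- amount of target at the outlet or at the end, in percent of the starting material put in, beta
- amount of target at the outlet or at the end, in percent of the starting material put in, delta
- amount of target at the outlet or at the end, in percent of the starting material put in, epsilon
- amount of target at the outlet or at the end, in percent of the starting material put in, gamma

The clock reads alike for south at 15.0 min and east at 10.0 min, and you read starting material 47.1% and 47.1%, target 16.2% and 16.3%. So starting material looks like one curve on that clock, but target does not: west at 15.0 min and south at 10.0 min also read alike, with starting material 58.3% and 59.4%, yet target stands at 14.8% in west and 10.9% in south.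

Next take the kept share, meaning target found per starting material lost, which is the selectivity on conversion. At the end of south it is 35.8%, at the end of east 35.7%, and at the end of west 36.5%. These three are readings at 25.0 min, and the share is no constant along a run: south gives 26.8% at 10.0 min, lower than at its last reading. In east it reads 35.0% at 15.0 min and 35.7% at 25.0 min, so I carry the late value to the late end of a closed flask and to no earlier moment.

Now the chain for gamma, the closed flask. South's reading at 10.0 min gives a first-order constant of 0.0521 min⁻¹, so 40 min leaves 12.4% starting material, and the kept share makes that 31.3% target.

The weak link is the first-order step. On the clock, it puts east's last reading at 14.2%, less than the 21.5% you read there. So drop it and use the curve itself. Gamma's clock lies a little past east's last reading, and a straight line through the last readings of south and east reaches 19.5% starting material there. That gives 28.8% target for gamma, and the same for beta, whose every slice is a closed flask for 40 min. The kept share was read with the partner charged at the start, so I carry it to neither delta nor epsilon.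

The forecast gave beta 30%, delta 44%, epsilon 34%, gamma 30% and named delta best, holding that “Slow feeding keeps partner low and spares it”.

    second catalyst + open intermediate ⇌ catalyst intermediate (K = 30.0 L mol⁻¹, k = 1.75 L mol⁻¹ s⁻¹)
    partner + target → over-reaction product (k = 0.189 L mol⁻¹ s⁻¹)
    partner + catalyst intermediate → second catalyst + target (k = 7.29 L mol⁻¹ s⁻¹)
    starting material + free catalyst ⇌ free catalyst + open intermediate (K = 2.20, k = 2.04 L mol⁻¹ s⁻¹)

Gamma gives 29.0%, beta 29.0%, delta 32.1% and epsilon 19.0%, so delta comes out highest. Target does not sit still in beta: the path from partner and target to over-reaction product, taken alone with the concentrations as charged, has a half-life of 6.8 min, shorter than the 40 min in the tube. Gamma ended with 19.3% starting material, and the kept share of what it lost is 28.9%; beta ended with 19.3%, which gives 28.9%.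

Readings and results are simulated for substances that don't exist; noise was put on by code.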